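(The readings come from a simulation for an exercise; scatter was added.)

13.0 % of the free catalyst charged to the flask stood to be lost, if each impurity takes one catalyst with it, and this is the number I carried: the poison share, impurity charged over catalyst charged.

the same everywhere: left-handed substrate 40 mM; right-handed substrate 40 mM; impurity 83 µM

|  | partner | free catalyst | remark |
|---|---|---|---|
| larch | 1.1 equiv | 0.8 mol% | run made earlier |
| elm | 1.1 equiv | 3.2 mol% | run made earlier |
| flask | 1.10 equiv | 1.6 mol% |  |

- larch (time / min: left-handed product / %, left-handed substrate / %): 6.00: 4.7, 47.5; 20.0: 9.6, 37.4; 30.0: 16.2, 35.4; 50.0: 22.3, 27.0
- elm (time / min: left-handed product / %, left-handed substrate / %): 6.00: 15.7, 36.7; 20.0: 30.9, 19.9; 30.0: 36.8, 15.0; 50.0: 40.2, 12.5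

(readings scatter by 1 percentage point)

- factor on the rate of making left-handed product when 50 % of the left-handed substrate and right-handed substrate together are converted if free catalyst is charged twice over
- factor on the rate when 50 % of the left-handed substrate and right-handed substrate together are converted if free catalyst is charged at 0.3 mol% instead

- free catalyst is single-handed; left-handed substrate and right-handed substrate are mirror images of each other, charged as a racemate, each of them at the stated concentration
- the analysis behind the earlier runs scatters by 1 percentage point, standard deviation

I read the two tables row against row, first as turnovers, left-handed product per catalyst charged. After 6.00 min the larch run stood at 11.8 and the elm run at 9.81, but a scatter of 1 percentage point on a larch reading of 4.7 % left that row too weak to show the poison shares of 25.9 % and 6.48 %. In the last row the elm run's left-handed product and left-handed substrate summed to 52.7 %, against 49.3 % in the larch run, and I kept that as a doubt, since right-handed substrate turning into left-handed substrate would show so. Twice the flask's loading is the elm loading, with its poison share, and 0.3 mol% has a poison share of 69.2 %. Counting working catalyst, I reckoned factors of 2.15 and 0.0664. The forecast printed the same, 2.15 and 0.066, holding that “The rate factor therefore equals the ratio of active catalyst”.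

The simulation gave 1.57 and 0.144, with spent catalyst, at 50 % conversion, at 13.0 % of the catalyst in the flask against a poison share of 13.0 %, and at 69.2 % with 0.3 mol% against 69.2 %, which leaves the rate per free catalyst at equal conversion changed by factors of 0.731 and 2.17.

    partner + free catalyst + right-handed substrate → free catalyst + right-handed product (k = 42.0 M⁻² min⁻¹)
    left-handed substrate ⇌ right-handed substrate (k = 0.00130 min⁻¹)
    partner + free catalyst + left-handed substrate → free catalyst + left-handed product (k = 1400 M⁻² min⁻¹)
    free catalyst + impurity → spent catalyst (k = 89000 M⁻¹ min⁻¹)

The flask took 3.62 h to reach 50 % conversion, less than the 4.44 h in which the two substrates halve their difference by interconversion. Right-handed substrate in the flask stood at 47.2 % after 50.0 min and at 30.7 % after 500 min, when right-handed product had reached 3.33 %.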